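## Retrosynthetic overview

- Ring A (C4a, C5, C6, C7, C8, C8a) of the chroman-2-one is a 3-acylphloroglucinol, that is, a folded tetraketide in which only C4a carries the stereogenic C4 branch. C5–C4a–C8a is therefore cut out as a 2-substituted malonyl unit, and C6–C7–C8 with the 3-phenylpropanoyl group as 6-phenylhexane-2,4-dione.
- Key disconnections: C5–C6 and C8–C8a, a [3+3] double C-acylation with the terminal carbon of the diketone dianion first and a magnesium-templated Claisen closure second. The O1–C2 lactone bond comes last.
- C4 is set before any ring exists, by amine-catalysed Michael addition of dimethyl malonate to 4-(benzyloxy)cinnamaldehyde. The aldehyde carbon becomes C2.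
- Ring order: ring A first. The lactone ring follows, closed on the oxygen at C8a once the C5 and C7 hydroxyls are blocked as benzyl ethers. Global hydrogenolysis ends the route.

Key step: step 7

Remark: atom labels C2 to C8a are those of the chroman-2-one skeleton of the target and denote the same atoms in all precursors; 1 is taken to be a catalogue compound.

## Route

**Step 1**
Reactants: 1 (E)-3-[4-(benzyloxy)phenyl]prop-2-enal; 2 dimethyl malonate
Product: 3 dimethyl 2-{(1R)-1-[4-(benzyloxy)phenyl]-3-oxopropyl}propanedioate
Conditions: (S)-2-[diphenyl(trimethylsilyloxy)methyl]pyrrolidine (10 mol %), PhCO2H (10 mol %), EtOH, 0 °C to rt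
Reagents that add atoms: none
Why: Iminium-catalysed asymmetric Michael addition, in which the CPh2(OSiMe3) group of the (S)-catalyst shields one face of the E, s-trans iminium ion of 1, so the malonate should add to the open Si face of the enal β-carbon and set the (R) centre that becomes C4.

**Step 2**
Reactants: 3 dimethyl 2-{(1R)-1-[4-(benzyloxy)phenyl]-3-oxopropyl}propanedioate
Product: 4 (3R)-3-[4-(benzyloxy)phenyl]-5-methoxy-4-(methoxycarbonyl)-5-oxopentanoic acid
Conditions: NaClO2, NaH2PO4, 2-methyl-2-butene, t-BuOH/H2O, 0 °C to rt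
Reagents that add atoms: sodium chlorite, [Na+].[O-]Cl=O
Why: The Pinnick oxidation converts the aldehyde to the acid under buffered conditions that leave the benzyl ether, the malonate C–H and the β-stereocentre untouched, 2-methyl-2-butene taking up the chlorinating by-product.

**Step 3**
Reactants: 4 (3R)-3-[4-(benzyloxy)phenyl]-5-methoxy-4-(methoxycarbonyl)-5-oxopentanoic acid
Product: 5 tert-butyl (3R)-3-[4-(benzyloxy)phenyl]-5-methoxy-4-(methoxycarbonyl)-5-oxopentanoate
Conditions: Cl3CC(=NH)Ot-Bu (2 equiv), CH2Cl2/cyclohexane, rt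
Reagents that add atoms: tert-butyl 2,2,2-trichloroacetimidate, CC(C)(C)OC(=N)C(Cl)(Cl)Cl
Why: Trichloroacetimidate esterification (tert-butyl transfer to the carboxylic acid) needs no base, so the malonate and the stereocentre are not disturbed, and it installs the one ester meant to outlast hydroxide, the dianion and methoxide.

**Step 4**
Reactants: 5 tert-butyl (3R)-3-[4-(benzyloxy)phenyl]-5-methoxy-4-(methoxycarbonyl)-5-oxopentanoate
Product: 6 2-{(1R)-1-[4-(benzyloxy)phenyl]-3-(tert-butoxy)-3-oxopropyl}propanedioic acid
Conditions: KOH (5 equiv), MeOH/THF/H2O, 40 °C; then 1 M HCl to pH 2–3, 0 °C, concentrate below 30 °C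
Reagents that add atoms: potassium hydroxide, [K+].[OH-]
Why: Saponification discriminates on steric grounds, both methyl esters being cleaved by hydroxide while the tert-butyl ester is inert, and cold acidification avoids decarboxylation of the malonic acid.

**Step 5**
Reactants: 6 2-{(1R)-1-[4-(benzyloxy)phenyl]-3-(tert-butoxy)-3-oxopropyl}propanedioic acid
Product: 7 tert-butyl (3R)-3-[4-(benzyloxy)phenyl]-5-chloro-4-(chlorocarbonyl)-5-oxopentanoate
Conditions: 1-chloro-N,N,2-trimethylprop-1-en-1-amine (2.2 equiv), CH2Cl2, 0 °C to rt; high vacuum, used at once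
Reagents that add atoms: 1-chloro-N,N,2-trimethylprop-1-en-1-amine, CC(C)=C(Cl)N(C)C
Why: Neutral acid chloride formation with an α-chloroenamine runs through an acyloxyiminium chloride and releases no HCl, which spares the tert-butyl ester that oxalyl chloride or SOCl2 would put at risk.

**Step 6**
Reactants: 8 pentane-2,4-dione; 9 benzyl bromide
Product: 11 6-phenylhexane-2,4-dione, via sodium lithium dianion 10 (not isolated)
Conditions: NaH (1.05 equiv), THF, 0 °C; n-BuLi (1.05 equiv), 0 °C; BnBr (1.0 equiv), 0 °C to rt; aq HCl
Reagents that add atoms: none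
Why: Terminal alkylation of a 1,3-diketone dianion, in which the terminal carbanion is by far the more nucleophilic site, so the SN2 benzylation should take place at C1 only.

**Step 7**
Reactants: 7 tert-butyl (3R)-3-[4-(benzyloxy)phenyl]-5-chloro-4-(chlorocarbonyl)-5-oxopentanoate; 11 6-phenylhexane-2,4-dione
Product: 16 tert-butyl (3S)-3-[4-(benzyloxy)phenyl]-3-[2,4,6-trihydroxy-3-(3-phenylpropanoyl)phenyl]propanoate, via sodium lithium dianion 12 (not isolated), via chlorocarbonylketene 13 (not isolated), via pyranone 14 (not isolated), via methyl triketo ester 15 (not isolated)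
Conditions: 11 (3 equiv), NaH (3 equiv), THF, 0 °C; n-BuLi (3 equiv), 0 °C; 7 (1 equiv) in THF added slowly at −78 °C, then to 0 °C; Mg(OMe)2 (8 equiv) in MeOH, 60 °C; cold 1 M HCl to pH 3
Reagents that add atoms: none
Why: Proposed new method: slow addition of 7 to three equivalents of the amine-free dianion 12 (metalated at C3 and at the less hindered C1 methyl group) should first cost one equivalent as base, the acidic malonyl hydrogen leaving with chloride to give chlorocarbonylketene 13, which has no acidic hydrogen and takes up the terminal carbanion of a second equivalent at its ketene carbon (C5–C6 bond); loss of the second chloride and capture of the resulting acylketene by the oxygen on C7 gives pyranone 14 as its salt. Mg(OMe)2 in methanol then opens 14 at the lactone carbonyl to triketo ester 15, in which C8, held in the magnesium chelate of the C7 and side-chain carbonyls, attacks the ester carbonyl C8a in a 6-exo-trig Claisen (Dieckmann-type) condensation that closes ring A (C8–C8a bond), and enolisation to the phenoxide makes this exit irreversible. The closest known reaction types are the terminal acylation of 1,3-diketone dianions by esters, the formation of 4-hydroxy-2-pyranones from malonyl dichlorides or chlorocarbonylketenes and enol derivatives, and the Mg(OMe)2-mediated Claisen cyclisation of 3,5,7-triketo esters and 6-(acylmethyl)-4-hydroxy-2-pyranones to acylphloroglucinols; new is their union in one flask on a 2-substituted malonyl dichloride. The step needs acylation on carbon in the final closure and one folding mode out of several: acylation on oxygen is reversible under methoxide, aldol attack of C4a on the side-chain ketone ends at a quaternary carbon that cannot aromatise, the singly activated CH2 next to the side-chain ketone is hardly enolised by methoxide, and the tert-butyl ester is too hindered to serve C6 as a rival Claisen acceptor. No stereocentre is formed, and C4 keeps its configuration because its hydrogen is not acidic and retro-Michael loss of the branch is held back while C4a is enolised or aromatic. The third equivalent of 12 takes up the acidic hydrogens of 14, and unused 11 is recovered after work-up.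

**Step 8**
Reactants: 16 tert-butyl (3S)-3-[4-(benzyloxy)phenyl]-3-[2,4,6-trihydroxy-3-(3-phenylpropanoyl)phenyl]propanoate; 9 benzyl bromide
Product: 17 tert-butyl (3S)-3-[4-(benzyloxy)phenyl]-3-[4,6-bis(benzyloxy)-2-hydroxy-3-(3-phenylpropanoyl)phenyl]propanoate
Conditions: BnBr (2.1 equiv), K2CO3 (2.5 equiv), acetone, 50 °C
Reagents that add atoms: benzyl bromide (compound 9, two equivalents), BrCc1ccccc1
Why: Williamson etherification under weak base, in which the C5 hydroxyl (para to the ketone) is the most acidic and the C7 hydroxyl the less hindered of the two ortho ones, while the C8a hydroxyl, wedged between the acyl group and the C4 branch and hydrogen-bonded to the ketone, should stay free, as in the usual 4,6-di-O-alkylation of 2,4,6-trihydroxyaryl ketones.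

**Step 9**
Reactants: 17 tert-butyl (3S)-3-[4-(benzyloxy)phenyl]-3-[4,6-bis(benzyloxy)-2-hydroxy-3-(3-phenylpropanoyl)phenyl]propanoate
Product: 19 (4S)-5,7-bis(benzyloxy)-4-[4-(benzyloxy)phenyl]-8-(3-phenylpropanoyl)chroman-2-one, via carboxylic acid 18 (not isolated)
Conditions: TFA/CH2Cl2 (1:4), 0 °C to rt; evaporate (toluene chase); 1-ethyl-3-(3-dimethylaminopropyl)carbodiimide hydrochloride (1.3 equiv), DMAP (10 mol %), CH2Cl2, 0 °C to rt
Reagents that add atoms: none
Why: Acidolysis of the tert-butyl ester (E1 loss of the tert-butyl group) followed by Steglich-type carbodiimide lactonisation, which can engage only the single free phenol at C8a and so fixes the 8-acyl regiochemistry without touching the non-acidic C4–H.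

**Step 10**
Reactants: 19 (4S)-5,7-bis(benzyloxy)-4-[4-(benzyloxy)phenyl]-8-(3-phenylpropanoyl)chroman-2-one
Product: 20 (4S)-5,7-dihydroxy-4-(4-hydroxyphenyl)-8-(3-phenylpropanoyl)chroman-2-one (CNP0383109.1)
Conditions: H2 (1 atm), 10% Pd/C, EtOAc, rt
Reagents that add atoms: none
Why: Catalytic hydrogenolysis of the three benzyl aryl ethers under neutral, aprotic conditions should leave the hydrogen-bonded aryl ketone and the aryl lactone intact and offers the freed C5 hydroxyl no acid or base to catalyse translactonisation.

## Compound list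

1 | (E)-3-[4-(benzyloxy)phenyl]prop-2-enal | O=C/C=C/c1ccc(OCc2ccccc2)cc1 | starting material
2 | dimethyl malonate | COC(=O)CC(=O)OC | starting material
3 | dimethyl 2-{(1R)-1-[4-(benzyloxy)phenyl]-3-oxopropyl}propanedioate | O=CC[C@@H](c1ccc(OCc2ccccc2)cc1)C(C(=O)OC)C(=O)OC | intermediate
4 | (3R)-3-[4-(benzyloxy)phenyl]-5-methoxy-4-(methoxycarbonyl)-5-oxopentanoic acid | OC(=O)C[C@@H](c1ccc(OCc2ccccc2)cc1)C(C(=O)OC)C(=O)OC | intermediate
5 | tert-butyl (3R)-3-[4-(benzyloxy)phenyl]-5-methoxy-4-(methoxycarbonyl)-5-oxopentanoate | CC(C)(C)OC(=O)C[C@@H](c1ccc(OCc2ccccc2)cc1)C(C(=O)OC)C(=O)OC | intermediate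
6 | 2-{(1R)-1-[4-(benzyloxy)phenyl]-3-(tert-butoxy)-3-oxopropyl}propanedioic acid | CC(C)(C)OC(=O)C[C@@H](c1ccc(OCc2ccccc2)cc1)C(C(=O)O)C(=O)O | intermediate
7 | tert-butyl (3R)-3-[4-(benzyloxy)phenyl]-5-chloro-4-(chlorocarbonyl)-5-oxopentanoate | CC(C)(C)OC(=O)C[C@@H](c1ccc(OCc2ccccc2)cc1)C(C(Cl)=O)C(Cl)=O | intermediate
8 | pentane-2,4-dione | CC(=O)CC(C)=O | starting material
9 | benzyl bromide | BrCc1ccccc1 | starting material
10 | sodium lithium 1,3-dianion of pentane-2,4-dione | [Na+].[Li+].C=C([O-])C=C(C)[O-] | intermediate
11 | 6-phenylhexane-2,4-dione | CC(=O)CC(=O)CCc1ccccc1 | intermediate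
12 | sodium lithium 1,3-dianion of 6-phenylhexane-2,4-dione (metalated at C1 and C3) | [Na+].[Li+].C=C([O-])C=C([O-])CCc1ccccc1 | intermediate
13 | tert-butyl (3S)-3-[4-(benzyloxy)phenyl]-4-(chlorocarbonyl)-5-oxopent-4-enoate (chlorocarbonylketene) | CC(C)(C)OC(=O)C[C@@H](c1ccc(OCc2ccccc2)cc1)C(=C=O)C(Cl)=O | intermediate
14 | tert-butyl (3S)-3-[4-(benzyloxy)phenyl]-3-[4-hydroxy-2-oxo-6-(2-oxo-4-phenylbutyl)-2H-pyran-3-yl]propanoate | CC(C)(C)OC(=O)C[C@@H](c1ccc(OCc2ccccc2)cc1)C1=C(O)C=C(CC(=O)CCc2ccccc2)OC1=O | intermediate
15 | tert-butyl (3R)-3-[4-(benzyloxy)phenyl]-4-(methoxycarbonyl)-5,7,9-trioxo-11-phenylundecanoate (epimers at C4 of the chain) | CC(C)(C)OC(=O)C[C@@H](c1ccc(OCc2ccccc2)cc1)C(C(=O)OC)C(=O)CC(=O)CC(=O)CCc1ccccc1 | intermediate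
16 | tert-butyl (3S)-3-[4-(benzyloxy)phenyl]-3-[2,4,6-trihydroxy-3-(3-phenylpropanoyl)phenyl]propanoate | CC(C)(C)OC(=O)C[C@@H](c1ccc(OCc2ccccc2)cc1)c1c(O)cc(O)c(C(=O)CCc2ccccc2)c1O | intermediate
17 | tert-butyl (3S)-3-[4-(benzyloxy)phenyl]-3-[4,6-bis(benzyloxy)-2-hydroxy-3-(3-phenylpropanoyl)phenyl]propanoate | CC(C)(C)OC(=O)C[C@@H](c1ccc(OCc2ccccc2)cc1)c1c(OCc2ccccc2)cc(OCc2ccccc2)c(C(=O)CCc2ccccc2)c1O | intermediate
18 | (3S)-3-[4-(benzyloxy)phenyl]-3-[4,6-bis(benzyloxy)-2-hydroxy-3-(3-phenylpropanoyl)phenyl]propanoic acid | OC(=O)C[C@@H](c1ccc(OCc2ccccc2)cc1)c1c(OCc2ccccc2)cc(OCc2ccccc2)c(C(=O)CCc2ccccc2)c1O | intermediate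
19 | (4S)-5,7-bis(benzyloxy)-4-[4-(benzyloxy)phenyl]-8-(3-phenylpropanoyl)chroman-2-one | O=C1C[C@@H](c2ccc(OCc3ccccc3)cc2)c2c(OCc3ccccc3)cc(OCc3ccccc3)c(C(=O)CCc3ccccc3)c2O1 | intermediate
20 | (4S)-5,7-dihydroxy-4-(4-hydroxyphenyl)-8-(3-phenylpropanoyl)chroman-2-one | O=C1C[C@@H](c2ccc(O)cc2)c2c(O)cc(O)c(C(=O)CCc3ccccc3)c2O1 | target

## Step count and risks

Total step count: 10.
Longest linear sequence: 9 (steps 1–5 and 7–10).

### Steps most likely to fail

**1. Step 7.**
- What may go wrong: proton transfer from the acidic intermediates to the dianion may outrun the terminal C-acylation. So may a second intermolecular acylation at the remaining chlorocarbonyl end, or attack through the central carbon of the diketone monoanion. The chain would then never be assembled cleanly.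
- Fallback (known reaction types, stepwise assembly of the same chain), setting out from 7: 7 is condensed with 2-(trimethylsilyloxy)propene in Et2O, −78 °C to rt. This is the established pyranone synthesis from malonyl dichlorides and silyl enol ethers. It gives tert-butyl (3S)-3-[4-(benzyloxy)phenyl]-3-(4-hydroxy-6-methyl-2-oxo-2H-pyran-3-yl)propanoate F1.
- The dianion of F1 (LDA, THF, −78 °C, metalated at the 4-oxygen and the 6-methyl group) is acylated with methyl 3-phenylpropanoate. This is the known side-chain acylation of 4-hydroxy-6-methyl-2-pyranone dianions.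
- The fallback comes back to the route at 14, now isolated and purified, which is then heated with Mg(OMe)2 in MeOH to reach 16.

**2. Step 8.**
- What may go wrong: poor site selectivity between the two hydroxyls ortho to the ketone, or benzylation on carbon at C6, would blur the only element that directs the lactone to C8a.
- Fallback (no protecting-group differentiation; separation and recycling instead), setting out from 16: 16 is treated with TFA in CH2Cl2, so that ester cleavage and lactonisation take place on both neighbouring hydroxyls.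
- This gives (4S)-4-[4-(benzyloxy)phenyl]-5,7-dihydroxy-8-(3-phenylpropanoyl)chroman-2-one F2 and its regioisomer (4S)-4-[4-(benzyloxy)phenyl]-5,7-dihydroxy-6-(3-phenylpropanoyl)chroman-2-one F3.
- The two are separated by chromatography, and F3 is returned to the acid medium for re-equilibration. F2 is hydrogenolysed (H2, Pd/C, EtOAc), which comes back to the route at 20.

**3. Step 5.**
- What may go wrong: loss of the tert-butyl ester, decarboxylation of the diacid, or premature dehydrochlorination and oligomerisation on concentration would hand an impure, unpurifiable electrophile to the key step.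
- Fallback (isolable active ester in place of the acid chloride), setting out from 6: 6 is coupled with pentafluorophenol (N,N'-dicyclohexylcarbodiimide, EtOAc, 0 °C). This gives the 1,1-bis(pentafluorophenyl) diester, tert-butyl (3R)-3-[4-(benzyloxy)phenyl]-5-oxo-5-(pentafluorophenoxy)-4-[(pentafluorophenoxy)carbonyl]pentanoate F4, which can be purified and stored.
- Like other activated aryl malonates, F4 reacts with bis-nucleophiles by elimination to a ketene. It is offered to dianion 12 under the conditions of step 7, and the fallback comes back to the route at 14 and from there at 16.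

## Further compounds

F1 | step 7 | tert-butyl (3S)-3-[4-(benzyloxy)phenyl]-3-(4-hydroxy-6-methyl-2-oxo-2H-pyran-3-yl)propanoate | CC(C)(C)OC(=O)C[C@@H](c1ccc(OCc2ccccc2)cc1)C1=C(O)C=C(C)OC1=O
F2 | step 8 | (4S)-4-[4-(benzyloxy)phenyl]-5,7-dihydroxy-8-(3-phenylpropanoyl)chroman-2-one | O=C1C[C@@H](c2ccc(OCc3ccccc3)cc2)c2c(O)cc(O)c(C(=O)CCc3ccccc3)c2O1
F3 | step 8 | (4S)-4-[4-(benzyloxy)phenyl]-5,7-dihydroxy-6-(3-phenylpropanoyl)chroman-2-one | O=C1C[C@@H](c2ccc(OCc3ccccc3)cc2)c2c(O)c(C(=O)CCc3ccccc3)c(O)cc2O1
F4 | step 5 | tert-butyl (3R)-3-[4-(benzyloxy)phenyl]-5-oxo-5-(pentafluorophenoxy)-4-[(pentafluorophenoxy)carbonyl]pentanoate | CC(C)(C)OC(=O)C[C@@H](c1ccc(OCc2ccccc2)cc1)C(C(=O)Oc1c(F)c(F)c(F)c(F)c1F)C(=O)Oc1c(F)c(F)c(F)c(F)c1F
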